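**Plan**

- Retrosynthesis: ring A (C4a–C5–C6–C7–C8–C8a) carries only O1 on C8a, the C4 methylene on C4a and one hydroxyl on C7. It is therefore cut into three alkynes at C4a–C8a, C5–C6 and C7–C8, two of them held together by the ring C chain C4–C3–C2–O1, with C7–OH traced back to C7–B.
- Further cuts: O1–C8a (ynol ether from the C2 alcohol), C3–C4 (enolate propargylation), C2–C3 (one-carbon homologation of a ring B aldehyde), and in ring B the C5'–C(CH3)2 bond (aromatic Claisen rearrangement) and the O–prenyl bonds.
- Forward: ring B is dressed on 2,4-dihydroxybenzaldehyde (steps 1–4) and the chain C2–C3–C4 is attached (steps 5–10). Rings C and A then close together in one ruthenium-catalysed [2+2+2] step, followed by C7–B oxidation, C5 desilylation and release of the 2'-phenol (steps 12–14).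
- Stereochemistry: the only stereocentre, C3 (R), is set in step 8 by alkylation of an (R)-4-benzyl-oxazolidinone imide enolate anti to the benzyl group and is not touched afterwards.

Key step: step 11

Remark: isoflavan numbering is used (O1, C2, C3, C4, C4a, C5–C8, C8a for rings C and A; primed numbers for ring B). SEM = 2-(trimethylsilyl)ethoxymethyl; Ar = 5-(2-methylbut-3-en-2-yl)-4-(3-methylbut-2-enyloxy)-2-(SEM-oxy)phenyl, the protected ring B.
Remark: an anion formed only by deprotonation of a numbered compound (alkoxide, enolate, acetylide, carboxylate, phenoxide) is treated as that compound and has no number of its own.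

**Route**

Step 1
Reactants: 1 2,4-dihydroxybenzaldehyde; 2 prenyl bromide (1-bromo-3-methylbut-2-ene)
Product: 3 2-hydroxy-4-(3-methylbut-2-enyloxy)benzaldehyde
Conditions: K2CO3 (1.1 equiv), acetone, reflux
Reagents that add atoms: none
Why: Williamson etherification should take place at the 4-hydroxyl, because the 2-hydroxyl is tied up in a hydrogen bond to the formyl group and is the weaker nucleophile under mild carbonate conditions.

Step 2
Reactants: 3 2-hydroxy-4-(3-methylbut-2-enyloxy)benzaldehyde
Product: 4 4-(3-methylbut-2-enyloxy)-2-(SEM-oxy)benzaldehyde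
Conditions: SEMCl, i-Pr2NEt, CH2Cl2, 0 °C to rt
Reagents that add atoms: 2-(trimethylsilyl)ethoxymethyl chloride, C[Si](C)(C)CCOCCl
Why: O-alkylation of the remaining phenol with the reactive chloromethyl ether (acetal protection) masks O2' with a group that tolerates alkoxides, hydride and organolithium reagents and is later removed by fluoride.

Step 3
Reactants: 4 4-(3-methylbut-2-enyloxy)-2-(SEM-oxy)benzaldehyde
Product: 5 4-hydroxy-5-(2-methylbut-3-en-2-yl)-2-(SEM-oxy)benzaldehyde
Conditions: EtOH/H2O (4:1), 130 °C, sealed tube, argon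
Reagents that add atoms: none
Why: Aromatic Claisen rearrangement ([3,3]-sigmatropic shift) of the aryl prenyl ether should deliver the inverted 1,1-dimethylallyl group to C5, the only unhindered ortho position since C3 lies between two oxygen substituents, with the protic medium accelerating the shift of an ether para to a carbonyl group and tautomerisation restoring the phenol.

Step 4
Reactants: 5 4-hydroxy-5-(2-methylbut-3-en-2-yl)-2-(SEM-oxy)benzaldehyde; 2 prenyl bromide
Product: 6 5-(2-methylbut-3-en-2-yl)-4-(3-methylbut-2-enyloxy)-2-(SEM-oxy)benzaldehyde (ArCHO)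
Conditions: K2CO3, DMF, rt
Reagents that add atoms: none
Why: Williamson etherification of the acidic para-formyl phenol with the reactive allylic bromide should proceed despite the neighbouring quaternary carbon and restores the 4'-O-prenyl ether of the target.

Step 5
Reactants: 6 ArCHO; 7 p-toluenesulfonylmethyl isocyanide (TosMIC)
Product: 9 2-Ar-acetonitrile, via N-(2-Ar-1-tosylvinyl)formamide 8 (not isolated)
Conditions: t-BuOK, DME, −40 °C; then MeOH, reflux
Reagents that add atoms: none
Why: Van Leusen reductive cyanation, in which the TosMIC anion adds to the aldehyde, the oxazoline opens under t-BuOK to formamide 8, and methanolysis of the formyl group followed by loss of sulfinate leaves the nitrile with the future C2 attached to C3.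

Step 6
Reactants: 9 2-Ar-acetonitrile
Product: 10 2-Ar-acetic acid
Conditions: KOH, EtOH/H2O, reflux; then 1 M HCl, 0 °C, to pH 3
Reagents that add atoms: potassium hydroxide, [K+].[OH-]; water, O
Why: Base hydrolysis of the nitrile through the primary amide gives the carboxylate under conditions to which the aryl ethers, the SEM acetal and both alkenes are inert, and brief cold acidification frees the acid.

Step 7
Reactants: 10 2-Ar-acetic acid; 11 (R)-4-benzyl-2-oxazolidinone
Product: 13 (R)-4-benzyl-3-(2-Ar-acetyl)oxazolidin-2-one, via mixed pivalic anhydride 12 (not isolated)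
Conditions: t-BuCOCl, Et3N, THF, −20 °C; then 11, LiCl, −20 °C to rt
Reagents that add atoms: pivaloyl chloride, CC(C)(C)C(=O)Cl (its atoms stay only in intermediate 12)
Why: N-Acylation of the oxazolidinone through the mixed anhydride, in which LiCl and Et3N make the oxazolidinone nucleophilic enough to attack the less hindered arylacetyl carbonyl of 12.

Step 8
Reactants: 13 (R)-4-benzyl-3-(2-Ar-acetyl)oxazolidin-2-one; 14 3-bromo-1-(trimethylsilyl)propyne
Product: 15 (R)-4-benzyl-3-[(2R)-2-Ar-5-(trimethylsilyl)pent-4-ynoyl]oxazolidin-2-one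
Conditions: NaN(SiMe3)2, THF, −78 °C; then 14, −78 to −40 °C
Reagents that add atoms: none
Why: Evans asymmetric alkylation, in which the sodium-chelated Z-enolate is attacked by the propargylic bromide on the face opposite the benzyl group of the (R)-auxiliary, which sets the (R) configuration of the future C3 and forms C3–C4.

Step 9
Reactants: 15 (R)-4-benzyl-3-[(2R)-2-Ar-5-(trimethylsilyl)pent-4-ynoyl]oxazolidin-2-one
Product: 16 (2R)-2-Ar-5-(trimethylsilyl)pent-4-yn-1-ol
Conditions: LiBH4, MeOH (1.1 equiv), THF, 0 °C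
Reagents that add atoms: none
Why: Reductive cleavage of the imide by borohydride attack at the exocyclic carbonyl gives the primary alcohol and the recoverable auxiliary without epimerising the α-aryl centre and without touching the silylalkyne.

Step 10
Reactants: 16 (2R)-2-Ar-5-(trimethylsilyl)pent-4-yn-1-ol; 17 trichloroethylene
Product: 19 [(4R)-4-Ar-5-(ethynyloxy)pent-1-yn-1-yl]trimethylsilane, via (E)-1,2-dichlorovinyl ether 18 (not isolated)
Conditions: KH, THF, 0 °C; 17, −50 °C to rt; then n-BuLi (2.5 equiv), −78 to −40 °C; MeOH, −78 °C; product kept cold and used at once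
Reagents that add atoms: none
Why: Alkoxide addition to dichloroacetylene generated from trichloroethylene gives dichlorovinyl ether 18, and n-BuLi then effects dehydrochlorination and chlorine–lithium exchange to the lithium alkoxyacetylide, which methanol protonates to the terminal ynol ether (dichlorovinyl ether route to alkynyl ethers).

Step 11
Reactants: 19 [(4R)-4-Ar-5-(ethynyloxy)pent-1-yn-1-yl]trimethylsilane; 20 ethynylboronic acid pinacol ester
Product: 21 (3R)-3-Ar-7-(4,4,5,5-tetramethyl-1,3,2-dioxaborolan-2-yl)-5-(trimethylsilyl)chromane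
Conditions: Cp*RuCl(cod) (10 mol %), 20 (3 equiv), ClCH2CH2Cl, rt, 19 added slowly, argon
Reagents that add atoms: none
Why: The Cp*RuCl fragment couples the ynol ether (C8a≡C8) and the silylalkyne (C4a≡C5) of 19 oxidatively to a ruthenacyclopentatriene, which forms C4a–C8a, and insertion of the boryl alkyne followed by reductive elimination forms C7–C8 and C5–C6, the whole being a [2+2+2] alkyne cyclotrimerisation. The closest known reactions are Cp*RuCl(cod)-catalysed cross-cyclotrimerisations of tethered 1,6- and 1,7-diynes with alkynylboronates and cyclotrimerisations of nitrogen- and oxygen-tethered diynes (ynamides, aryl ynol ethers) with monoalkynes. Ring C closes as a six-membered ring by oxidative cyclisation of the 1,7-diyne tether O1–C2–C3–C4 on the metal, and ring A closes as the new benzene ring by alkyne insertion and reductive elimination. No stereocentre is formed, and C3 lies in the tether, two bonds from each reacting alkyne, and meets neither acid nor base, so the configuration from step 8 is carried through. Regioselectivity (boron at C7, not C6) rests on the trimethylsilyl group at C5, which should make the boron-bearing alkyne carbon bond to the unhindered terminus C8 so that boron ends meta to silicon, as found for diynes with one substituted terminus under this catalyst. Cross- over homo-trimerisation is favoured by slow addition of 19 to an excess of 20 at room temperature, where the ynol ether is thermally safe, and the hindered 1,1-dimethylallyl and prenyl alkenes of ring B should not compete with alkynes for ruthenium.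

Step 12
Reactants: 21 (3R)-3-Ar-7-(4,4,5,5-tetramethyl-1,3,2-dioxaborolan-2-yl)-5-(trimethylsilyl)chromane
Product: 22 (3R)-3-Ar-5-(trimethylsilyl)chroman-7-ol
Conditions: NaBO3·4H2O, THF/H2O (1:1), rt
Reagents that add atoms: sodium perborate tetrahydrate, [Na+].[Na+].O[B-]1(O)OO[B-](O)(O)OO1 (dimeric anion, water of crystallisation not shown)
Why: Oxidation of the aryl–boron bond by perborate proceeds by peroxide addition to boron and 1,2-aryl shift to oxygen, which places the hydroxyl exactly at C7 and leaves the aryl–silicon bond, the SEM acetal and both alkenes untouched.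

Step 13
Reactants: 22 (3R)-3-Ar-5-(trimethylsilyl)chroman-7-ol
Product: 23 (3R)-3-Ar-chroman-7-ol
Conditions: KOSiMe3 (3 equiv), DMSO/H2O, 70 °C, argon; then aq NH4Cl
Reagents that add atoms: none
Why: Base-mediated protodesilylation, in which silanolate or hydroxide adds to the aryl silicon and the pentacoordinate silicate is protonated at C5 by water, under a base too weak to eliminate the prenyl ether or to deprotonate C3, whereas acid would cleave the prenyl ether.

Step 14
Reactants: 23 (3R)-3-Ar-chroman-7-ol
Product: 24 Manuifolin D, (3R)-3-[2-hydroxy-5-(2-methylbut-3-en-2-yl)-4-(3-methylbut-2-enyloxy)phenyl]chroman-7-ol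
Conditions: Bu4NF, H2NCH2CH2NH2, DMF, 60 °C; then aq NH4Cl
Reagents that add atoms: none
Why: Fluoride-induced fragmentation of the SEM ether (attack at silicon, loss of ethylene and formaldehyde) frees the 2'-phenol under non-acidic conditions that spare the prenyl ether, with ethylenediamine trapping formaldehyde before it can hydroxymethylate the electron-rich phenols.

**Compound list**

1 | 2,4-dihydroxybenzaldehyde | O=Cc1ccc(O)cc1O | starting material
2 | prenyl bromide (1-bromo-3-methylbut-2-ene) | CC(C)=CCBr | starting material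
3 | 2-hydroxy-4-(3-methylbut-2-enyloxy)benzaldehyde | O=Cc1ccc(OCC=C(C)C)cc1O | intermediate
4 | 4-(3-methylbut-2-enyloxy)-2-(SEM-oxy)benzaldehyde | O=Cc1ccc(OCC=C(C)C)cc1OCOCC[Si](C)(C)C | intermediate
5 | 4-hydroxy-5-(2-methylbut-3-en-2-yl)-2-(SEM-oxy)benzaldehyde | O=Cc1cc(C(C)(C)C=C)c(O)cc1OCOCC[Si](C)(C)C | intermediate
6 | 5-(2-methylbut-3-en-2-yl)-4-(3-methylbut-2-enyloxy)-2-(SEM-oxy)benzaldehyde (ArCHO) | O=Cc1cc(C(C)(C)C=C)c(OCC=C(C)C)cc1OCOCC[Si](C)(C)C | intermediate
7 | p-toluenesulfonylmethyl isocyanide (TosMIC) | Cc1ccc(cc1)S(=O)(=O)C[N+]#[C-] | starting material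
8 | N-[2-Ar-1-(4-methylphenylsulfonyl)ethenyl]formamide (alkene geometry not defined) | O=CNC(=Cc1cc(C(C)(C)C=C)c(OCC=C(C)C)cc1OCOCC[Si](C)(C)C)S(=O)(=O)c1ccc(C)cc1 | intermediate (not isolated)
9 | 2-Ar-acetonitrile | N#CCc1cc(C(C)(C)C=C)c(OCC=C(C)C)cc1OCOCC[Si](C)(C)C | intermediate
10 | 2-Ar-acetic acid | OC(=O)Cc1cc(C(C)(C)C=C)c(OCC=C(C)C)cc1OCOCC[Si](C)(C)C | intermediate
11 | (R)-4-benzyl-2-oxazolidinone | O=C1N[C@H](Cc2ccccc2)CO1 | starting material
12 | 2-Ar-acetic pivalic anhydride | CC(C)(C)C(=O)OC(=O)Cc1cc(C(C)(C)C=C)c(OCC=C(C)C)cc1OCOCC[Si](C)(C)C | intermediate (not isolated)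
13 | (R)-4-benzyl-3-(2-Ar-acetyl)oxazolidin-2-one | O=C(Cc1cc(C(C)(C)C=C)c(OCC=C(C)C)cc1OCOCC[Si](C)(C)C)N1[C@H](Cc2ccccc2)COC1=O | intermediate
14 | 3-bromo-1-(trimethylsilyl)propyne | C[Si](C)(C)C#CCBr | starting material
15 | (R)-4-benzyl-3-[(2R)-2-Ar-5-(trimethylsilyl)pent-4-ynoyl]oxazolidin-2-one | C=CC(C)(C)c1cc([C@@H](CC#C[Si](C)(C)C)C(=O)N2[C@H](Cc3ccccc3)COC2=O)c(OCOCC[Si](C)(C)C)cc1OCC=C(C)C | intermediate
16 | (2R)-2-Ar-5-(trimethylsilyl)pent-4-yn-1-ol | C=CC(C)(C)c1cc([C@@H](CC#C[Si](C)(C)C)CO)c(OCOCC[Si](C)(C)C)cc1OCC=C(C)C | intermediate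
17 | trichloroethylene | ClC=C(Cl)Cl | starting material
18 | [(4R)-4-Ar-5-{[(E)-1,2-dichloroethenyl]oxy}pent-1-yn-1-yl]trimethylsilane | C=CC(C)(C)c1cc([C@@H](CC#C[Si](C)(C)C)CO/C(Cl)=C\Cl)c(OCOCC[Si](C)(C)C)cc1OCC=C(C)C | intermediate (not isolated)
19 | [(4R)-4-Ar-5-(ethynyloxy)pent-1-yn-1-yl]trimethylsilane (ynol ether diyne) | C=CC(C)(C)c1cc([C@@H](CC#C[Si](C)(C)C)COC#C)c(OCOCC[Si](C)(C)C)cc1OCC=C(C)C | intermediate
20 | ethynylboronic acid pinacol ester | C#CB1OC(C)(C)C(C)(C)O1 | starting material
21 | (3R)-3-Ar-7-(4,4,5,5-tetramethyl-1,3,2-dioxaborolan-2-yl)-5-(trimethylsilyl)chromane | C=CC(C)(C)c1cc([C@@H]2COc3cc(B4OC(C)(C)C(C)(C)O4)cc([Si](C)(C)C)c3C2)c(OCOCC[Si](C)(C)C)cc1OCC=C(C)C | intermediate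
22 | (3R)-3-Ar-5-(trimethylsilyl)chroman-7-ol | C=CC(C)(C)c1cc([C@@H]2COc3cc(O)cc([Si](C)(C)C)c3C2)c(OCOCC[Si](C)(C)C)cc1OCC=C(C)C | intermediate
23 | (3R)-3-Ar-chroman-7-ol | C=CC(C)(C)c1cc([C@@H]2COc3cc(O)ccc3C2)c(OCOCC[Si](C)(C)C)cc1OCC=C(C)C | intermediate
24 | Manuifolin D | C=CC(C)(C)c1cc([C@@H]2COc3cc(O)ccc3C2)c(O)cc1OCC=C(C)C | target

**Summary**

Total step count: 14. Longest linear sequence: 14 steps (1 to 24); all other components are commercial.

**Steps most likely to fail**

1. Step 11. The terminal ynol ether may oligomerise or decompose on ruthenium faster than the hindered silylalkyne enters the metallacycle, or homo-coupling of the diyne may outrun capture by the boryl alkyne. The fallback buys ring A instead of building it; it sets out from imide 13 and returns at 23. Compound 13 would be alkylated under the conditions of step 8 with commercial 2-bromo-4-chlorobenzyl bromide, with the same facial control, to give (R)-4-benzyl-3-[(2R)-2-Ar-3-(2-bromo-4-chlorophenyl)propanoyl]oxazolidin-2-one F1. LiBH4 reduction would give (2R)-2-Ar-3-(2-bromo-4-chlorophenyl)propan-1-ol F2. Copper-catalysed intramolecular O-arylation at the bromide (CuI, 1,10-phenanthroline, Cs2CO3, toluene, 110 °C) would close ring C to (3R)-3-Ar-7-chlorochromane F3. Palladium-catalysed hydroxylation of the aryl chloride (Pd2(dba)3, 2-di-tert-butylphosphino-2',4',6'-triisopropylbiphenyl, KOH, dioxane/H2O, 100 °C) would then give 23.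

2. Step 10. The potassium alkoxide may transfer the trimethylsilyl group from the alkyne to oxygen before it is captured, or the ynol ether may be lost on isolation. The fallback avoids any alkoxide; it sets out from alcohol 16 and returns at 19. Compound 16 would be formylated (HCO2H, dicyclohexylcarbodiimide, 4-dimethylaminopyridine, CH2Cl2) to (2R)-2-Ar-5-(trimethylsilyl)pent-4-yn-1-yl formate F4. Dichloromethylenation of the formate carbonyl (PPh3, CCl4, THF, 60 °C) would give [(4R)-4-Ar-5-(2,2-dichloroethenyloxy)pent-1-yn-1-yl]trimethylsilane F5. Treatment with n-BuLi (THF, −78 °C) and a methanol quench would then give 19 by elimination and chlorine–lithium exchange.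

3. Step 3. The liberated phenol may undergo abnormal Claisen rearrangement or cyclise onto the new alkene, and the ether may be cleaved instead of rearranging. The fallback forms the C5'–C(CH3)2 bond by cross-coupling; it sets out from 1 and returns at 6. Compound 1 would be brominated (Br2, AcOH) to 5-bromo-2,4-dihydroxybenzaldehyde F6, prenylated at O4 as in step 1 to 5-bromo-2-hydroxy-4-(3-methylbut-2-enyloxy)benzaldehyde F7, and protected as in step 2 to 5-bromo-4-(3-methylbut-2-enyloxy)-2-(SEM-oxy)benzaldehyde F8. A γ-selective Suzuki–Miyaura allylation of F8 with 3-methylbut-2-enylboronic acid pinacol ester (Pd(OAc)2, 1,1'-bis(di-tert-butylphosphino)ferrocene, K3PO4, THF/H2O, 60 °C) would build the quaternary benzylic carbon directly and give 6.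

**Further compounds**

F1 | step 11 | (R)-4-benzyl-3-[(2R)-2-Ar-3-(2-bromo-4-chlorophenyl)propanoyl]oxazolidin-2-one | C=CC(C)(C)c1cc([C@@H](Cc2ccc(Cl)cc2Br)C(=O)N2[C@H](Cc3ccccc3)COC2=O)c(OCOCC[Si](C)(C)C)cc1OCC=C(C)C
F2 | step 11 | (2R)-2-Ar-3-(2-bromo-4-chlorophenyl)propan-1-ol | C=CC(C)(C)c1cc([C@@H](Cc2ccc(Cl)cc2Br)CO)c(OCOCC[Si](C)(C)C)cc1OCC=C(C)C
F3 | step 11 | (3R)-3-Ar-7-chlorochromane | C=CC(C)(C)c1cc([C@@H]2COc3cc(Cl)ccc3C2)c(OCOCC[Si](C)(C)C)cc1OCC=C(C)C
F4 | step 10 | (2R)-2-Ar-5-(trimethylsilyl)pent-4-yn-1-yl formate | C=CC(C)(C)c1cc([C@@H](CC#C[Si](C)(C)C)COC=O)c(OCOCC[Si](C)(C)C)cc1OCC=C(C)C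
F5 | step 10 | [(4R)-4-Ar-5-(2,2-dichloroethenyloxy)pent-1-yn-1-yl]trimethylsilane | C=CC(C)(C)c1cc([C@@H](CC#C[Si](C)(C)C)COC=C(Cl)Cl)c(OCOCC[Si](C)(C)C)cc1OCC=C(C)C
F6 | step 3 | 5-bromo-2,4-dihydroxybenzaldehyde | O=Cc1cc(Br)c(O)cc1O
F7 | step 3 | 5-bromo-2-hydroxy-4-(3-methylbut-2-enyloxy)benzaldehyde | O=Cc1cc(Br)c(OCC=C(C)C)cc1O
F8 | step 3 | 5-bromo-4-(3-methylbut-2-enyloxy)-2-(SEM-oxy)benzaldehyde | O=Cc1cc(Br)c(OCC=C(C)C)cc1OCOCC[Si](C)(C)C
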